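# Ebenfuran III (21): synthesis design built on an oxygen-to-carbon methoxymethyl shift

## The problem

Ebenfuran III (21) is a 2-arylbenzofuran. A phloroglucinol-type benzo ring A (C3a, C4–C7, C7a) is fused along C3a–C7a to the furan ring B (O1, C2, C3), and a resorcinol ring C is attached to C2 through the single bond C2–C1'. The molecule has no stereocentre and its only alkene ends in a gem-dimethyl group. Nothing has to be set or relayed in space, so every difficulty is one of position and functional-group tolerance.

On ring A the three oxygens (O1, 4-OH, 6-OMe) must end up different. They activate C5 and C7 alike, yet the prenyl chain belongs on C5 only. C3 needs a formyl group, but a formylating electrophile would find C5 and C7 at least as attractive, so the aldehyde carbon must arrive by a process that can reach C3 alone.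

Three parts are fragile: the 4-OH/5-prenyl pair (chroman in acid, chromene with quinone oxidants), the aldehyde between 4-OH and 2'-OH (sensitive to hydride, organometallics and amines), and the free polyphenol (air-sensitive in base). Oxidative and acidic steps must therefore precede prenylation, and the last unmasking must be mild and basic.

The enabling feature is that the one-carbon substituent on C3 stands 1,3 to O1 across C2. That carbon can be stored as the CH2 of a methoxymethyl ether on the ring A oxygen that becomes O1, and passed to C3 while this oxygen closes ring B onto a diarylalkyne. Because O1 and O4 are both ortho to C3a, the alkyne precursor can carry two identical methoxymethyl ethers on a symmetric ring A. Either oxygen then closes to the same benzofuran, and the one left over protects O4.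

## Retrosynthesis

**Ring C oxygens (21 ⇒ 20).** The end of the route is fixed first. The O–H bonds at C2' and C4' are traced back to the O–acyl bonds of the dipivalate 20.
- Acid-labile groups are excluded by the 4-OH/5-prenyl pair, and hydrogenolysis by the alkene.
- Esters fall off in basic methanol. They also make the 2'-oxygen a poor nucleophile, which the ring closure needs.
- The skeleton is unchanged, but 20 is a robust, chromatographable monophenol.
- The forward step must cleave two hindered aryl esters without touching the aldehyde.

**Prenyl chain (20 ⇒ 18 ⇒ 17 ⇒ 15 + 16).** The C5–CH2 bond is cut as a [3,3] shift from O4.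
- Intermolecular prenylation cannot tell C5 from C7. From O4, however, C5 is the only ortho carbon that carries hydrogen, since the other ortho position is the ring fusion C3a.
- The 1,1-dimethylallyl ether 18 inverts during the shift through dienone 19 and delivers the linear prenyl group directly.
- Ether 18 comes from the propargyl ether 17 by semihydrogenation. Ether 17 comes from phenol 15 and the tertiary chloride 16.
- The precursor 15 is five carbons smaller and has a single free phenol.
- The forward steps must form a tertiary ether on a crowded phenol and rearrange it below the temperature at which it fragments.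

**Aldehyde and O4 (15 ⇒ 14 ⇒ 12).** No skeletal bond is cut. The O4–H bond returns to the methoxymethyl ether of 14, and the formyl group returns to the CH2OMe group of 12, one two-electron oxidation lower.
- This order places the quinone oxidant and the acid ahead of the prenyl group.
- A C3 ester would cost a reduction and a reoxidation. A C3 methyl would cost a four-electron oxidation. The ether is the closest stable neighbour of the aldehyde.
- The forward oxidation must remove hydride from one benzylic CH2 of an electron-rich heteroarene and then stop, which the deactivating aldehyde ensures.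

**Ring B (12 ⇒ 10).** O1–C2 and C3–CH2 are cut together, giving the isomeric diarylalkyne 10.
- Cutting O1–C2 alone would leave a 3-unsubstituted benzofuran and the unsolved C3/C5/C7 formylation problem.
- Cutting C2–C1' would still require a fully substituted benzofuran partner.
- The double cut removes one ring, restores mirror symmetry to ring A, and turns the aldehyde carbon into part of a protecting group.
- Divalent platinum has to make a ring A ether oxygen add 5-endo to the alkyne carbon bearing ring C. The methoxymethyl group must then move to C3 faster than the vinyl–metal bond is protonated.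
- Ring A donors polarise the alkyne against this addition, so an electrophilic catalyst (CO-ligated) and rigorously aprotic conditions are planned.

**Alkyne (10 ⇒ 7 + 9).** The C(sp)–C1' bond is cut.
- Iodide 9 is electron-poor and hindered on one side only, so it should couple near room temperature with the valuable alkyne 7.
- The neighbouring cut at ring A would pair the sluggish, doubly ortho-substituted iodide 4 with a precious alkyne whose pivalates would not survive basic desilylation.
- The two fragments are of similar size, and each holds one ring.

**Fragments (7 ⇒ 6 ⇒ 4 + 5; 4 ⇒ 3 ⇒ 2 ⇒ 1; 9 ⇒ 8).**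
- Alkyne 7 is the desilylated form of 6, made from iodide 4 and the cheap alkyne 5, which can be used in excess against the hindered iodide.
- The C–I bond of 4 is traced to aryllithium 3. It forms between the two chelating acetal oxygens of 2, the bis-methoxymethyl ether of commercial 1.
- Electrophilic iodination of 2 would not distinguish its three activated positions.
- Dipivalate 9 is the acylated form of commercial 8.

## Roads not taken

**Alternative 1:** Ring A is removed altogether by cutting C7a–C7, C7–C6, C5–C4 and C4–C3a. This leaves the furyl diazoketone A1 and the methoxyalkyne A2, which already carries the prenyl chain.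
- *Forward key step.* Irradiation turns A1 into a furylketene by Wolff rearrangement. The ketene adds [2+2] to A2, the cyclobutenone opens in a four-electron process, and a six-electron closure onto the free furan position gives phenol ester A3.
- *Merits.* OH, prenyl and OMe are set on C4, C5 and C6 in one regiodefined operation. This is clearly better than the chosen plan, which spends steps 9 to 12 on the prenyl group.
- *Weak points.*
  - A1 is a 2,3,5-trisubstituted furan that needs its own multistep assembly and diazo transfer or homologation.
  - A2 is a non-commercial, acid- and heat-sensitive skipped enyne ynol ether.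
  - The carbene and ketene intermediates meet a nucleophilic trisubstituted alkene.
  - The electrocyclisation must overcome furan aromaticity.
  - A3 holds C3 as an ester, so a hydride reduction and a reoxidation follow in the presence of a free o-prenylphenol.
  - Its ring C acetals must be removed with acid while the 4-OH/5-prenyl pair is present.
- *Comparison.* The chosen plan offers commercial building blocks, a catalytic isomerisation without diazo or photochemical equipment, a C3 carbon one mild oxidation from the aldehyde, and a basic last step.

**Alternative 2:** Only O1–C2 is cut, but from the 3-aroyl lactone A4, in which the future C3 carbon substituent is the lactone carbonyl.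
- *Forward key step.* Catalytic methoxide in methanol opens A4 to a phenol β-keto ester. The liberated phenol adds to the aryl ketone, and acid dehydration gives the benzofuran ester A5.
- *Merits.* The closure needs no transition metal, uses cheap reagents, and fixes both the O1–C2 connectivity and the C3 carbon unambiguously. In cost and scalability of the ring closure it is better than platinum catalysis.
- *Weak points.*
  - Ring A must already carry three different oxygens (lactone, silyl ether, methyl ether) on a non-commercial benzofuranone.
  - The acetic acid carbon of that benzofuranone has to be placed between two oxygens.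
  - C-acylation of the lactone enolate competes with O-acylation.
  - A phenolic silyl ether is exposed to methoxide.
  - The ester again costs a reduction and a reoxidation.
  - The ring C acetals again call for acid late in the route.
- *Comparison.* The overall length would be similar. The chosen plan keeps ring A symmetric until the closure itself desymmetrises it, avoids hydride chemistry entirely, and uses ring C groups that also serve as the selectivity element of the key step.

**Alternative 3:** The C2=C3 double bond is cut, leading to keto ester A6.
- *Forward key step.* Low-valent titanium couples the acetyl ketone with the neighbouring aryl ester carbonyl and gives the 3-methylbenzofuran A7.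
- *Merits.* A6 is one esterification away from simple aromatic building blocks. This is probably the shortest access to the 2-arylbenzofuran core, shorter than steps 1 to 7 here, and the reductive keto–ester coupling is dependable for benzofurans.
- *Weak points.*
  - C3 arrives as a methyl group. A four-electron oxidation must be carried out on an electron-rich heteroarene in competition with ring attack and with the oxidisable benzyl ether CH2 of A7.
  - The titanium reagent is superstoichiometric, and its Lewis-acidic chlorides threaten the ring C acetals.
  - Ring A must be desymmetrised beforehand (benzyl ether against ester oxygen).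
  - The final acetal removal again needs acid next to the o-prenylphenol.
- *Comparison.* The chosen plan concedes the shorter core synthesis. In return it offers a C3 carbon that is already oxygenated, a catalytic and atom-neutral closure, and an endgame free of acid.

Key step: step 7

Assumption: 21 is taken as the open hydroxy aldehyde. Ring–chain tautomerism of the 3-formyl group with the 2'-hydroxyl (cyclic hemiacetal) is regarded as an equilibrium of the same compound.

## Steps

Step 1
Reactants: 1 5-methoxyresorcinol
Product: 2 1-methoxy-3,5-bis(methoxymethoxy)benzene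
Conditions: MOMCl (2.6 equiv), i-Pr2NEt (3 equiv), CH2Cl2, 0 °C to rt
Reagents that add atoms: chloromethyl methyl ether, COCCl
Why: Williamson-type O-alkylation of both phenols with a hard α-chloro ether under amine base, where C-alkylation does not compete. The two acetals later direct the lithiation, supply the migrating C1 unit and protect O4.

Step 2
Reactants: 2 1-methoxy-3,5-bis(methoxymethoxy)benzene
Product: 4 2-iodo-5-methoxy-1,3-bis(methoxymethoxy)benzene, via aryllithium 3 (not isolated)
Conditions: n-BuLi (1.1 equiv), THF, 0 °C; then I2, −78 °C to rt
Reagents that add atoms: iodine, II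
Why: Directed ortho-metalation; the position flanked by two chelating methoxymethoxy groups should be more acidic and better coordinated than those next to the simple methyl ether, and iodine traps aryllithium 3 at that carbon. Electrophilic iodination would not offer this site control.

Step 3
Reactants: 4 2-iodo-5-methoxy-1,3-bis(methoxymethoxy)benzene; 5 trimethylsilylacetylene
Product: 6 {[4-methoxy-2,6-bis(methoxymethoxy)phenyl]ethynyl}trimethylsilane
Conditions: 5 (2 equiv), PdCl2(PPh3)2 (5 mol %), CuI (10 mol %), Et3N/DMF, 70 °C, sealed vessel, degassed
Reagents that add atoms: none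
Why: Sonogashira coupling; the hindered, electron-rich iodide is paired with a small, cheap alkyne in excess and heated to compensate for slow oxidative addition. Acetals and the methyl ether are inert.

Step 4
Reactants: 6 {[4-methoxy-2,6-bis(methoxymethoxy)phenyl]ethynyl}trimethylsilane
Product: 7 2-ethynyl-5-methoxy-1,3-bis(methoxymethoxy)benzene
Conditions: K2CO3 (0.2 equiv), MeOH/THF, rt
Reagents that add atoms: none
Why: Base-catalysed protodesilylation of an alkynylsilane by methanol; nothing else in 6 is base-sensitive.

Step 5
Reactants: 8 4-iodoresorcinol
Product: 9 4-iodo-1,3-phenylene bis(2,2-dimethylpropanoate)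
Conditions: PivCl (2.4 equiv), Et3N (3 equiv), DMAP (5 mol %), CH2Cl2, 0 °C to rt
Reagents that add atoms: pivaloyl chloride, CC(C)(C)C(=O)Cl
Why: DMAP-catalysed acylation of both phenols. The bulky esters resist tertiary amines, activate the iodide for coupling and later mute the 2'-oxygen.

Step 6
Reactants: 7 2-ethynyl-5-methoxy-1,3-bis(methoxymethoxy)benzene; 9 4-iodo-1,3-phenylene bis(2,2-dimethylpropanoate)
Product: 10 4-{[4-methoxy-2,6-bis(methoxymethoxy)phenyl]ethynyl}-1,3-phenylene bis(2,2-dimethylpropanoate)
Conditions: PdCl2(PPh3)2 (3 mol %), CuI (5 mol %), Et3N, THF, rt to 40 °C, degassed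
Reagents that add atoms: none
Why: Sonogashira coupling of an activated aryl iodide with a terminal arylalkyne under mild conditions. A tertiary amine base leaves the aryl pivalates intact, and exclusion of oxygen suppresses oxidative alkyne dimerisation.

Step 7
Reactants: 10 4-{[4-methoxy-2,6-bis(methoxymethoxy)phenyl]ethynyl}-1,3-phenylene bis(2,2-dimethylpropanoate)
Product: 12 4-[6-methoxy-3-(methoxymethyl)-4-(methoxymethoxy)benzofuran-2-yl]-1,3-phenylene bis(2,2-dimethylpropanoate), via oxonium vinylplatinum zwitterion 11 (not isolated)
Conditions: PtCl2 (5–10 mol %), CO (1 atm), dry toluene, 4 Å molecular sieves, 80 °C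
Reagents that add atoms: none
Why: This is the known PtCl2-catalysed intramolecular carboalkoxylation of ortho-alkynylphenyl alkoxymethyl ethers, applied here to a diarylalkyne. Divalent platinum, made more electrophilic by the CO ligand, binds the alkyne of 10, and a ring A methoxymethyl ether oxygen adds anti to the metal at the alkyne carbon bearing ring C; this 5-endo-dig closure forms O1–C2, closes ring B and gives zwitterion 11. The oxonium of 11 releases its CH2OMe group as a methoxycarbenium ion, which the nucleophilic platinum-bearing C3 captures within the ion pair, so that C3–CH2 forms, PtCl2 is regenerated and the net change is an atom-neutral 1,3 oxygen-to-carbon shift. No stereocentre is created. Choice between the two ring A oxygens is irrelevant because 10 is mirror-symmetric about the alkyne axis and both closures give 12, while 4-exo attack at the other alkyne carbon is geometrically excluded. Selectivity against ring C rests on the 2'-oxygen being an ester oxygen, whose lone pair is engaged by the pivaloyl carbonyl and whose acyl group is a poor migrating cation. The carbon shift must outrun protodemetalation of 11, hence dry toluene, sieves and the absence of any protic additive. The C1 unit can end only on C3, so C5 and C7 remain untouched.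

Step 8
Reactants: 12 4-[6-methoxy-3-(methoxymethyl)-4-(methoxymethoxy)benzofuran-2-yl]-1,3-phenylene bis(2,2-dimethylpropanoate)
Product: 14 4-[3-formyl-6-methoxy-4-(methoxymethoxy)benzofuran-2-yl]-1,3-phenylene bis(2,2-dimethylpropanoate), via methyl hemiacetal 13 (not isolated)
Conditions: DDQ (1.3 equiv), CH2Cl2/pH 7 phosphate buffer (10:1), 0 °C to rt
Reagents that add atoms: water, O
Why: DDQ oxidation of an electron-rich arylmethyl ether, the reaction type used to cleave p-methoxybenzyl ethers. The dialkoxybenzofuran is a better donor than anisole, and the resulting cation is stabilised by the ether oxygen and by O1 through C2. Water gives hemiacetal 13, which loses methanol, and the aldehyde deactivates 14 against further oxidation; the buffer protects the 4-O acetal.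

Step 9
Reactants: 14 4-[3-formyl-6-methoxy-4-(methoxymethoxy)benzofuran-2-yl]-1,3-phenylene bis(2,2-dimethylpropanoate)
Product: 15 4-(3-formyl-4-hydroxy-6-methoxybenzofuran-2-yl)-1,3-phenylene bis(2,2-dimethylpropanoate)
Conditions: 3 M aq. HCl, THF, 45 °C
Reagents that add atoms: none
Why: Acid hydrolysis of an aryl methoxymethyl acetal, helped by the hydrogen bond that the freed 4-OH forms to the 3-formyl group. Hindered aryl pivalates hydrolyse far more slowly in dilute acid, the aqueous medium prevents acetalisation of the aldehyde, and no prenyl group is present yet.

Step 10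
Reactants: 15 4-(3-formyl-4-hydroxy-6-methoxybenzofuran-2-yl)-1,3-phenylene bis(2,2-dimethylpropanoate); 16 3-chloro-3-methylbut-1-yne
Product: 17 4-{3-formyl-6-methoxy-4-[(2-methylbut-3-yn-2-yl)oxy]benzofuran-2-yl}-1,3-phenylene bis(2,2-dimethylpropanoate)
Conditions: 16 (2 equiv), DBU (2 equiv), CuCl2 (1 mol %), MeCN, 0 °C to rt
Reagents that add atoms: none
Why: Copper-catalysed propargylic etherification of a phenol with a tertiary propargylic chloride, which proceeds through an activated copper acetylide species rather than SN2 and works best with acidic, acceptor-substituted phenols such as 15. The 4-OH is the only free hydroxyl.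

Step 11
Reactants: 17 4-{3-formyl-6-methoxy-4-[(2-methylbut-3-yn-2-yl)oxy]benzofuran-2-yl}-1,3-phenylene bis(2,2-dimethylpropanoate)
Product: 18 4-{3-formyl-6-methoxy-4-[(2-methylbut-3-en-2-yl)oxy]benzofuran-2-yl}-1,3-phenylene bis(2,2-dimethylpropanoate)
Conditions: H2 (1 atm), 5% Pd/CaCO3 poisoned with Pb(OAc)2, quinoline, EtOAc, rt, stopped after one equivalent of H2
Reagents that add atoms: none
Why: Lindlar-type semihydrogenation of a terminal alkyne. The poisoned catalyst leaves the aryl aldehyde, the benzofuran and the tertiary allylic C–O bond alone.

Step 12
Reactants: 18 4-{3-formyl-6-methoxy-4-[(2-methylbut-3-en-2-yl)oxy]benzofuran-2-yl}-1,3-phenylene bis(2,2-dimethylpropanoate)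
Product: 20 4-[3-formyl-4-hydroxy-6-methoxy-5-(3-methylbut-2-enyl)benzofuran-2-yl]-1,3-phenylene bis(2,2-dimethylpropanoate), via cyclohexadienone 19 (not isolated)
Conditions: PhNEt2, 130 °C, Ar
Reagents that add atoms: none
Why: Aromatic Claisen rearrangement. The [3,3] shift can reach only C5, the sole hydrogen-bearing ortho carbon of O4, and allyl inversion turns the 1,1-dimethylallyl ether into the linear prenyl group. Dienone 19 carries H at C5 and should enolise to 20 before any onward Cope shift, and the basic solvent suppresses acid-induced chroman formation.

Step 13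
Reactants: 20 4-[3-formyl-4-hydroxy-6-methoxy-5-(3-methylbut-2-enyl)benzofuran-2-yl]-1,3-phenylene bis(2,2-dimethylpropanoate)
Product: 21 ebenfuran III, 2-(2,4-dihydroxyphenyl)-4-hydroxy-6-methoxy-5-(3-methylbut-2-enyl)benzofuran-3-carbaldehyde
Conditions: K2CO3 (3 equiv), MeOH, 0 °C to rt, Ar; then aq. NH4Cl
Reagents that add atoms: none
Why: Base-mediated transesterification of aryl esters, whose phenoxide leaving groups make even pivalates labile to methoxide. The aldehyde is non-enolisable, the prenyl group is inert to base, and the near-neutral quench avoids cyclisation of the o-prenylphenol.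

## Compound list

1 | 5-methoxyresorcinol | COc1cc(O)cc(O)c1 | starting material
2 | 1-methoxy-3,5-bis(methoxymethoxy)benzene | COCOc1cc(OC)cc(OCOC)c1 | intermediate
3 | [4-methoxy-2,6-bis(methoxymethoxy)phenyl]lithium (not isolated) | [Li]c1c(OCOC)cc(OC)cc1OCOC | intermediate
4 | 2-iodo-5-methoxy-1,3-bis(methoxymethoxy)benzene | COCOc1cc(OC)cc(OCOC)c1I | intermediate
5 | trimethylsilylacetylene | C#C[Si](C)(C)C | starting material
6 | {[4-methoxy-2,6-bis(methoxymethoxy)phenyl]ethynyl}trimethylsilane | COCOc1cc(OC)cc(OCOC)c1C#C[Si](C)(C)C | intermediate
7 | 2-ethynyl-5-methoxy-1,3-bis(methoxymethoxy)benzene | COCOc1cc(OC)cc(OCOC)c1C#C | intermediate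
8 | 4-iodoresorcinol | Oc1ccc(I)c(O)c1 | starting material
9 | 4-iodo-1,3-phenylene bis(2,2-dimethylpropanoate) | CC(C)(C)C(=O)Oc1ccc(I)c(OC(=O)C(C)(C)C)c1 | intermediate
10 | 4-{[4-methoxy-2,6-bis(methoxymethoxy)phenyl]ethynyl}-1,3-phenylene bis(2,2-dimethylpropanoate) | COCOc1cc(OC)cc(OCOC)c1C#Cc1ccc(OC(=O)C(C)(C)C)cc1OC(=O)C(C)(C)C | intermediate
11 | 1-(methoxymethyl)benzofuran-1-ium-3-yl dichloroplatinate zwitterion derived from 10, ancillary CO ligand omitted (not isolated) | COC[O+]1C(c2ccc(OC(=O)C(C)(C)C)cc2OC(=O)C(C)(C)C)=C([Pt-](Cl)Cl)c2c(OCOC)cc(OC)cc21 | intermediate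
12 | 4-[6-methoxy-3-(methoxymethyl)-4-(methoxymethoxy)benzofuran-2-yl]-1,3-phenylene bis(2,2-dimethylpropanoate) | COCc1c(-c2ccc(OC(=O)C(C)(C)C)cc2OC(=O)C(C)(C)C)oc2cc(OC)cc(OCOC)c12 | intermediate
13 | 4-{3-[hydroxy(methoxy)methyl]-6-methoxy-4-(methoxymethoxy)benzofuran-2-yl}-1,3-phenylene bis(2,2-dimethylpropanoate), racemic and transient (not isolated) | COC(O)c1c(-c2ccc(OC(=O)C(C)(C)C)cc2OC(=O)C(C)(C)C)oc2cc(OC)cc(OCOC)c12 | intermediate
14 | 4-[3-formyl-6-methoxy-4-(methoxymethoxy)benzofuran-2-yl]-1,3-phenylene bis(2,2-dimethylpropanoate) | O=Cc1c(-c2ccc(OC(=O)C(C)(C)C)cc2OC(=O)C(C)(C)C)oc2cc(OC)cc(OCOC)c12 | intermediate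
15 | 4-(3-formyl-4-hydroxy-6-methoxybenzofuran-2-yl)-1,3-phenylene bis(2,2-dimethylpropanoate) | O=Cc1c(-c2ccc(OC(=O)C(C)(C)C)cc2OC(=O)C(C)(C)C)oc2cc(OC)cc(O)c12 | intermediate
16 | 3-chloro-3-methylbut-1-yne | CC(C)(Cl)C#C | starting material
17 | 4-{3-formyl-6-methoxy-4-[(2-methylbut-3-yn-2-yl)oxy]benzofuran-2-yl}-1,3-phenylene bis(2,2-dimethylpropanoate) | O=Cc1c(-c2ccc(OC(=O)C(C)(C)C)cc2OC(=O)C(C)(C)C)oc2cc(OC)cc(OC(C)(C)C#C)c12 | intermediate
18 | 4-{3-formyl-6-methoxy-4-[(2-methylbut-3-en-2-yl)oxy]benzofuran-2-yl}-1,3-phenylene bis(2,2-dimethylpropanoate) | O=Cc1c(-c2ccc(OC(=O)C(C)(C)C)cc2OC(=O)C(C)(C)C)oc2cc(OC)cc(OC(C)(C)C=C)c12 | intermediate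
19 | 4-[3-formyl-6-methoxy-5-(3-methylbut-2-enyl)-4-oxo-4,5-dihydrobenzofuran-2-yl]-1,3-phenylene bis(2,2-dimethylpropanoate), racemic and transient (not isolated) | O=Cc1c(-c2ccc(OC(=O)C(C)(C)C)cc2OC(=O)C(C)(C)C)oc2c1C(=O)C(CC=C(C)C)C(OC)=C2 | intermediate
20 | 4-[3-formyl-4-hydroxy-6-methoxy-5-(3-methylbut-2-enyl)benzofuran-2-yl]-1,3-phenylene bis(2,2-dimethylpropanoate) | O=Cc1c(-c2ccc(OC(=O)C(C)(C)C)cc2OC(=O)C(C)(C)C)oc2cc(OC)c(CC=C(C)C)c(O)c12 | intermediate
21 | ebenfuran III, 2-(2,4-dihydroxyphenyl)-4-hydroxy-6-methoxy-5-(3-methylbut-2-enyl)benzofuran-3-carbaldehyde | COc1cc2oc(-c3ccc(O)cc3O)c(C=O)c2c(O)c1CC=C(C)C | target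

## Count and least certain steps

Total step count: 13. Longest linear sequence: 12 steps, from 1 through steps 1–4 and 6–13. Step 5 is the only side branch.

**Key step (step 7).**
- *Risk.* The most likely failure is protodemetalation of the vinylplatinum stage by traces of proton sources, so that the methoxymethyl unit is lost instead of transferred. The three donors on ring A also polarise the alkyne so that the carbon bearing ring C is its electron-richer end. This slows the 5-endo addition and gives Lewis-acid cleavage of the acetals, or participation of the pivalate carbonyl, more time to occur.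
- *Fallback.* It sets out from 10. Electrophilic iodocyclisation (I2, CH2Cl2, rt), in which iodide removes the methoxymethyl group from the oxonium, should give 4-[3-iodo-6-methoxy-4-(methoxymethoxy)benzofuran-2-yl]-1,3-phenylene bis(2,2-dimethylpropanoate) F1. Iodine–magnesium exchange with i-PrMgCl·LiCl (THF, −40 °C), which hindered aryl esters tolerate, gives the 3-(chloromagnesio)benzofuran F2. Formylation with DMF returns to the route at 14 and replaces steps 7 and 8.

**Oxidation (step 8).**
- *Risk.* Hydride abstraction may be slowed by crowding between the 4-O acetal and the twisted ring C. Oxidative attack or coupling at the free ring A positions may then compete, or the acidic hydroquinone by-product may strip the acetal early.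
- *Fallback.* It sets out from 12 and separates ionisation from oxidation. Aqueous HCl in THF at 50 °C removes the 4-O acetal and exchanges the benzylic methoxy group for hydroxyl through the O1-stabilised cation. This gives 4-[4-hydroxy-3-(hydroxymethyl)-6-methoxybenzofuran-2-yl]-1,3-phenylene bis(2,2-dimethylpropanoate) F3. MnO2 in CH2Cl2 then oxidises the benzylic alcohol and returns to the route at 15, so steps 8 and 9 are both replaced.

**Etherification (step 10).**
- *Risk.* The hydrogen-bonded, peri-crowded phenoxide may be too poor a nucleophile. Dehydrochlorination of 16 by DBU, or slow base-induced pivaloyl transfer, could then take over.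
- *Fallback.* It sets out from 15. A Tsuji–Trost O-allylation with tert-butyl 2-methylbut-3-en-2-yl carbonate and Pd(PPh3)4 (THF, 0 °C) lets a dimethylallyl complex of divalent palladium be attacked at its tertiary end under kinetic control. This returns to the route directly at 18. Steps 10 and 11 are replaced, and no compound outside the list is made (F0).

**Claisen shift (step 12).**
- *Risk.* The tertiary allyl ether may fragment (loss of the C5 unit as a diene, with return of the phenol) faster than it rearranges. The acceptor-substituted ring raises the barrier, and onward Cope migration towards C7 or closure of the o-prenylphenol to a chroman could erode the product on prolonged heating.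
- *Fallback.* It sets out from 15 with a primary allyl group that cannot fragment in this way.
  - Allyl bromide and K2CO3 in DMF give 4-[4-(allyloxy)-3-formyl-6-methoxybenzofuran-2-yl]-1,3-phenylene bis(2,2-dimethylpropanoate) F4.
  - Aromatic Claisen rearrangement (PhNEt2, 190 °C) gives 4-(5-allyl-3-formyl-4-hydroxy-6-methoxybenzofuran-2-yl)-1,3-phenylene bis(2,2-dimethylpropanoate) F5.
  - Cross-metathesis with 2-methylbut-2-ene (second-generation Grubbs catalyst, CH2Cl2, 40 °C) returns to the route at 20.

**First alkynylation (step 3).**
- *Risk.* Oxidative addition to the doubly ortho-substituted, electron-rich iodide may be so slow that alkyne homocoupling and reductive loss of iodine dominate.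
- *Fallback.* It sets out from 2 and avoids cross-coupling at this carbon. Aryllithium 3, generated as in step 2, is quenched with DMF to give 4-methoxy-2,6-bis(methoxymethoxy)benzaldehyde F6. Ohira–Bestmann homologation with dimethyl (1-diazo-2-oxopropyl)phosphonate (K2CO3, MeOH, rt) returns to the route at 7 and replaces steps 2 to 4.

## Further compounds

F1 | step 7 | 4-[3-iodo-6-methoxy-4-(methoxymethoxy)benzofuran-2-yl]-1,3-phenylene bis(2,2-dimethylpropanoate) | Ic1c(-c2ccc(OC(=O)C(C)(C)C)cc2OC(=O)C(C)(C)C)oc2cc(OC)cc(OCOC)c12
F2 | step 7 | {2-[2,4-bis(pivaloyloxy)phenyl]-6-methoxy-4-(methoxymethoxy)benzofuran-3-yl}magnesium chloride | Cl[Mg]c1c(-c2ccc(OC(=O)C(C)(C)C)cc2OC(=O)C(C)(C)C)oc2cc(OC)cc(OCOC)c12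
F3 | step 8 | 4-[4-hydroxy-3-(hydroxymethyl)-6-methoxybenzofuran-2-yl]-1,3-phenylene bis(2,2-dimethylpropanoate) | OCc1c(-c2ccc(OC(=O)C(C)(C)C)cc2OC(=O)C(C)(C)C)oc2cc(OC)cc(O)c12
F0 | step 10 | none | none
F4 | step 12 | 4-[4-(allyloxy)-3-formyl-6-methoxybenzofuran-2-yl]-1,3-phenylene bis(2,2-dimethylpropanoate) | O=Cc1c(-c2ccc(OC(=O)C(C)(C)C)cc2OC(=O)C(C)(C)C)oc2cc(OC)cc(OCC=C)c12
F5 | step 12 | 4-(5-allyl-3-formyl-4-hydroxy-6-methoxybenzofuran-2-yl)-1,3-phenylene bis(2,2-dimethylpropanoate) | O=Cc1c(-c2ccc(OC(=O)C(C)(C)C)cc2OC(=O)C(C)(C)C)oc2cc(OC)c(CC=C)c(O)c12
F6 | step 3 | 4-methoxy-2,6-bis(methoxymethoxy)benzaldehyde | COCOc1cc(OC)cc(OCOC)c1C=O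
A1 | alternative 1 | methyl 2-[2,4-bis(methoxymethoxy)phenyl]-5-(2-diazoacetyl)furan-3-carboxylate | COC(=O)c1cc(C(=O)C=[N+]=[N-])oc1-c1ccc(OCOC)cc1OCOC
A2 | alternative 1 | 1-methoxy-5-methylhex-4-en-1-yne | COC#CCC=C(C)C
A3 | alternative 1 | methyl 2-[2,4-bis(methoxymethoxy)phenyl]-4-hydroxy-6-methoxy-5-(3-methylbut-2-enyl)benzofuran-3-carboxylate | COC(=O)c1c(-c2ccc(OCOC)cc2OCOC)oc2cc(OC)c(CC=C(C)C)c(O)c12
A4 | alternative 2 | 3-[2,4-bis(methoxymethoxy)benzoyl]-6-methoxy-4-(triisopropylsilyloxy)benzofuran-2(3H)-one (racemic, enolisable) | COCOc1ccc(C(=O)C2C(=O)Oc3cc(OC)cc(O[Si](C(C)C)(C(C)C)C(C)C)c32)c(OCOC)c1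
A5 | alternative 2 | methyl 2-[2,4-bis(methoxymethoxy)phenyl]-6-methoxy-4-(triisopropylsilyloxy)benzofuran-3-carboxylate | COC(=O)c1c(-c2ccc(OCOC)cc2OCOC)oc2cc(OC)cc(O[Si](C(C)C)(C(C)C)C(C)C)c12
A6 | alternative 3 | 2-acetyl-3-(benzyloxy)-5-methoxyphenyl 2,4-bis(methoxymethoxy)benzoate | CC(=O)c1c(OCc2ccccc2)cc(OC)cc1OC(=O)c1ccc(OCOC)cc1OCOC
A7 | alternative 3 | 4-(benzyloxy)-2-[2,4-bis(methoxymethoxy)phenyl]-6-methoxy-3-methylbenzofuran | Cc1c(-c2ccc(OCOC)cc2OCOC)oc2cc(OC)cc(OCc3ccccc3)c12
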